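**Retrosynthetic overview**

1. The strategy rests on one feature of the ten-membered ring (C1–C10): the run C2(O)–C3–C4 bonded to the sp2 carbon C5 (exocyclic C16) is a ring-opened cyclopropanol joined to a 2-bromoalkene. The ring is therefore cut at C4–C5 and closed last, as the C2 ketone.
2. The seco precursor is ring A (C1, C10–C14) carrying a 1-hydroxycyclopropyl group at C1 and, at C10, the chain C9–C5 with the finished lactone (C7–O–C19–C17–C8) and C5(Br)=C16. Chlorine is put on C6 at the very end by inversion of a 6-epi alcohol.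
3. The lactone comes from an intramolecular samarium Reformatsky reaction of a 7-O-(2-bromopropanoyl) C8 ketone; C6–C7 from a boron aldol reaction with 2-bromoacrolein; C8–C9 from addition of a 2-lithioallyl ether to the C9 aldehyde.
4. Ring A comes from a catalytic enantioselective Diels–Alder reaction of (E)-piperylene with methyl (E)-2-methyl-4-oxobut-2-enoate (sets C1, C10, C11). The ester becomes the cyclopropanol (Kulinkovich), and the alkene becomes the 12α-oxygen and 13α,14α-epoxide.
5. Order of ring formation: ring A, cyclopropane, epoxide, lactone, ten-membered ring (the cyclopropane is consumed in closing it).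

Key step: step 22

Convention: briarane numbering (C1–C20) is used for every intermediate; in ring A, β is the face that carries the C15 methyl group.

Assumption: the oxazaborolidinium catalyst of step 2 is taken to shield one dienophile face, as its formyl-bound binding model suggests; the catalyst enantiomer that leads to the (1S,5S,6S) adduct is chosen by trial.

**Step 1**
Reactants: 1 2,2-dimethoxyacetaldehyde; 2 methyl 2-(triphenylphosphoranylidene)propanoate
Product: 4 methyl (E)-2-methyl-4-oxobut-2-enoate, via methyl (E)-4,4-dimethoxy-2-methylbut-2-enoate 3 (not isolated)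
Conditions: CH2Cl2/H2O, rt; then 2 M HCl, THF, rt
Reagents that add atoms: water, O
Why: Wittig olefination with a stabilised α-methyl ylide should give the (E)-trisubstituted enoate, and the allylic dimethyl acetal is then hydrolysed by dilute acid without touching the ester.

**Step 2**
Reactants: 4 methyl (E)-2-methyl-4-oxobut-2-enoate; 5 (E)-penta-1,3-diene
Product: 6 methyl (1S,5S,6S)-6-formyl-1,5-dimethylcyclohex-3-ene-1-carboxylate
Conditions: 3,3-diphenyl-1-(o-tolyl)tetrahydro-1H,3H-pyrrolo[1,2-c][1,3,2]oxazaborole (20 mol %) of the handedness that delivers the (1S,5S,6S) adduct, Tf2NH (17 mol %), CH2Cl2, −78 to −40 °C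
Reagents that add atoms: none
Why: Enantioselective Diels–Alder reaction under chiral oxazaborolidinium catalysis: the catalyst binds the formyl group, the unsubstituted diene terminus bonds to the activated β-carbon C1 and the methyl-bearing terminus to C10 (ortho rule), the endo transition state places the formyl group cis to the C11 methyl, the E geometry of 4 places the ester trans to the formyl group and the C15 methyl cis to it, and the shielded face of the catalyst fixes the absolute sense, so that C1, C10 and C11 are set together.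

**Step 3**
Reactants: 6 methyl (1S,5S,6S)-6-formyl-1,5-dimethylcyclohex-3-ene-1-carboxylate
Product: 7 methyl (1S,5S,6S)-6-(dimethoxymethyl)-1,5-dimethylcyclohex-3-ene-1-carboxylate
Conditions: HC(OMe)3, PPTS (cat.), MeOH, rt
Reagents that add atoms: trimethyl orthoformate, COC(OC)OC; methanol, CO
Why: Acid-catalysed acetalisation masks the C9 aldehyde under conditions mild enough to leave the adjacent C10 stereocentre untouched.

**Step 4**
Reactants: 7 methyl (1S,5S,6S)-6-(dimethoxymethyl)-1,5-dimethylcyclohex-3-ene-1-carboxylate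
Product: 8 1-[(1S,5S,6S)-6-(dimethoxymethyl)-1,5-dimethylcyclohex-3-en-1-yl]cyclopropan-1-ol
Conditions: EtMgBr (3 equiv, slow addition), Ti(OiPr)4 (0.5 equiv), THF, 0 °C to rt
Reagents that add atoms: ethylmagnesium bromide, CC[Mg]Br
Why: Kulinkovich cyclopropanation: the titanacyclopropane formed from EtMgBr and Ti(OiPr)4 acts as a 1,2-dicarbanion and adds twice to the only carbonyl group present, the cis-disubstituted ring alkene and the acetal being inert.

**Step 5**
Reactants: 8 1-[(1S,5S,6S)-6-(dimethoxymethyl)-1,5-dimethylcyclohex-3-en-1-yl]cyclopropan-1-ol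
Product: 9 triethylsilyl ether of cyclopropanol 8
Conditions: TESCl, imidazole, DMAP (cat.), DMF, 40 °C
Reagents that add atoms: chlorotriethylsilane, CC[Si](Cl)(CC)CC
Why: Silylation protects the cyclopropanol against the oxidants, bases and Lewis acids that follow, and a triethylsilyl ether can later be cleaved in the presence of tert-butyldimethylsilyl ethers.

**Step 6**
Reactants: 9 triethylsilyl ether of cyclopropanol 8
Product: 10 12α,13α-epoxide of 9
Conditions: mCPBA, NaHCO3, CH2Cl2, 0 °C
Reagents that add atoms: 3-chloroperbenzoic acid, OOC(=O)c1cccc(Cl)c1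
Why: Prilezhaev epoxidation: the bulky silyloxycyclopropyl group holds the equatorial position at C1, so the C15 methyl is axial on the β face next to the allylic C11 methyl, and the peracid should add to the open α face.

**Step 7**
Reactants: 10 12α,13α-epoxide of 9
Product: 11 12α-hydroxy-13-ene (allylic alcohol)
Conditions: Et2Al(TMP) [from lithium 2,2,6,6-tetramethylpiperidide and Et2AlCl], toluene, 0 °C
Reagents that add atoms: none
Why: Aluminium amide-promoted isomerisation of an epoxide to an allylic alcohol by syn β-elimination: the aluminium binds the epoxide oxygen on the α face and the amide removes the accessible secondary α-hydrogen on C14 in preference to the hindered tertiary H11, which leaves the 12α-oxygen in place and moves the alkene to C13=C14.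

**Step 8**
Reactants: 11 12α-hydroxy-13-ene (allylic alcohol)
Product: 12 12α-hydroxy-13α,14α-epoxide
Conditions: VO(acac)2 (cat.), t-BuOOH, CH2Cl2, 0 °C to rt
Reagents that add atoms: tert-butyl hydroperoxide, CC(C)(C)OO
Why: Vanadium-catalysed hydroxyl-directed epoxidation delivers oxygen from the face of the 12α-hydroxyl, which sets C13 and C14 cis to it.

**Step 9**
Reactants: 12 12α-hydroxy-13α,14α-epoxide
Product: 14 ring-A C9 aldehyde 12-O-triethylsilyl ether, via collidinium N,O-acetal triflate 13 (not isolated)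
Conditions: TESOTf (3 equiv), 2,4,6-collidine (5 equiv), CH2Cl2, 0 °C; then H2O, rt
Reagents that add atoms: triethylsilyl triflate, CC[Si](CC)(CC)OS(=O)(=O)C(F)(F)F; water, O
Why: The silyl triflate silylates the 12-hydroxyl and ionises the dimethyl acetal to a collidinium salt that water hydrolyses to the aldehyde, a base-buffered acetal cleavage that spares silyl ethers and the hindered epoxide.

**Step 10**
Reactants: 15 2,3-dibromoprop-1-ene
Product: 16 1-{[(2-bromoprop-2-en-1-yl)oxy]methyl}-4-methoxybenzene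
Conditions: 4-methoxybenzyl alcohol, NaH, THF/DMF, 0 °C to rt
Reagents that add atoms: 4-methoxybenzyl alcohol, COc1ccc(CO)cc1
Why: Williamson ether synthesis at the allylic bromide, the vinylic bromide being inert to SN2.

**Step 11**
Reactants: 14 ring-A C9 aldehyde 12-O-triethylsilyl ether; 16 1-{[(2-bromoprop-2-en-1-yl)oxy]methyl}-4-methoxybenzene
Product: 18 (9R)-9-hydroxy-8-methylene adduct, via 2-lithioallyl 4-methoxybenzyl ether 17 (not isolated)
Conditions: 16, t-BuLi (2 equiv), Et2O, −78 °C; then 14, −78 °C; aq NH4Cl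
Reagents that add atoms: none
Why: Bromine–lithium exchange and 1,2-addition to the aldehyde under Felkin–Anh control, the quaternary C1 being the large group anti to the nucleophile and H10 flanking its path, which should give the 9R alcohol.

**Step 12**
Reactants: 18 (9R)-9-hydroxy-8-methylene adduct
Product: 19 9-O-tert-butyldimethylsilyl ether of 18
Conditions: TBSOTf, 2,6-lutidine, CH2Cl2, −78 to 0 °C
Reagents that add atoms: tert-butyldimethylsilyl triflate, CC(C)(C)[Si](C)(C)OS(=O)(=O)C(F)(F)F
Why: Silyl triflate silylation of the hindered secondary alcohol gives the robust C9 protecting group carried to the end.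

**Step 13**
Reactants: 19 9-O-tert-butyldimethylsilyl ether of 18
Product: 20 (9R)-C8 ketone with 7-O-(4-methoxybenzyl)
Conditions: OsO4 (cat.), NaIO4, 2,6-lutidine, dioxane/H2O, rt
Reagents that add atoms: osmium tetroxide (catalytic oxygen donor), O=[Os](=O)(=O)=O; sodium periodate, [Na+].[O-]I(=O)(=O)=O
Why: Lemieux–Johnson oxidative cleavage of the only alkene in the molecule turns the 1,1-disubstituted C8 methylene into the C8 ketone.

**Step 14**
Reactants: 21 acrolein
Product: 23 2-bromoprop-2-enal, via 2,3-dibromopropanal 22 (not isolated)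
Conditions: Br2, CH2Cl2, 0 °C; then Et3N, 0 °C
Reagents that add atoms: bromine, BrBr
Why: Bromine addition followed by dehydrobromination of the acidic α-hydrogen gives the C6–C5–C16 unit, used freshly prepared.

**Step 15**
Reactants: 20 (9R)-C8 ketone with 7-O-(4-methoxybenzyl); 23 2-bromoprop-2-enal
Product: 25 (6S,7S,9R)-aldol adduct, via dibutylboron (Z)-enolate 24 (not isolated)
Conditions: Bu2BOTf, iPr2NEt, CH2Cl2, −78 °C; then 23, −78 to −20 °C; pH 7 buffer, MeOH, H2O2, 0 °C
Reagents that add atoms: none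
Why: Boron aldol reaction: the (Z)-enolate formed on the alkoxymethyl side adds through a chair Zimmerman–Traxler transition state (6,7-syn), and with the C9–OSi bond opposed to the enolate C–O bond the aldehyde approaches the face remote from ring A, which sets C7 syn to C9.

**Step 16**
Reactants: 25 (6S,7S,9R)-aldol adduct
Product: 26 6-O-tert-butyldimethylsilyl ether of 25
Conditions: TBSOTf, 2,6-lutidine, CH2Cl2, −78 °C
Reagents that add atoms: tert-butyldimethylsilyl triflate, CC(C)(C)[Si](C)(C)OS(=O)(=O)C(F)(F)F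
Why: Low-temperature silylation caps the allylic 6-hydroxyl before retro-aldol cleavage can intervene.

**Step 17**
Reactants: 26 6-O-tert-butyldimethylsilyl ether of 25
Product: 27 7-hydroxy C8 ketone
Conditions: DDQ, CH2Cl2/pH 7 buffer, 0 °C
Reagents that add atoms: none
Why: Oxidative cleavage of the 4-methoxybenzyl ether by DDQ frees only the 7-hydroxyl, silyl ethers, epoxide and bromoalkene being inert.

**Step 18**
Reactants: 27 7-hydroxy C8 ketone
Product: 28 7-O-(2-bromopropanoyl) C8 ketone
Conditions: 2-bromopropanoyl bromide, pyridine, CH2Cl2, −20 °C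
Reagents that add atoms: 2-bromopropanoyl bromide, CC(Br)C(Br)=O
Why: Acylation of the α-hydroxy ketone installs C17, C18 and C19 as a bromo ester whose halogen marks the site of enolate formation, its configuration being irrelevant.

**Step 19**
Reactants: 28 7-O-(2-bromopropanoyl) C8 ketone
Product: 30 β-hydroxy-γ-lactone (7S,8S,17R), via samarium enolate 29 (not isolated)
Conditions: SmI2 (2.2 equiv), THF, −78 °C; aq NH4Cl
Reagents that add atoms: none
Why: Intramolecular samarium Reformatsky reaction: SmI2 reduces the α-bromo ester to a trivalent samarium enolate that adds to the chelated C8 ketone in a five-membered aldol closure, the bulky C9 residue taking the lactone face opposite to the C6 substituent and to the C17 methyl, so that 8-OH is cis to C6 and the methyl cis to 8-OH, C17 being also the epimerisable, thermodynamically preferred centre.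

**Step 20**
Reactants: 30 β-hydroxy-γ-lactone (7S,8S,17R)
Product: 31 cyclopropanol 12-ol
Conditions: HF·pyridine, pyridine, THF, 0 °C
Reagents that add atoms: none
Why: Buffered fluoride cleaves the two triethylsilyl ethers while the two hindered tert-butyldimethylsilyl ethers, which are far less labile, should remain.

**Step 21**
Reactants: 31 cyclopropanol 12-ol
Product: 32 seco-4,5 cyclopropanol alkenyl bromide (12-acetate)
Conditions: Ac2O, pyridine, CH2Cl2, 0 °C to rt
Reagents that add atoms: acetic anhydride, CC(=O)OC(C)=O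
Why: Acetylation without strong acyl-transfer catalysis takes the secondary 12-hydroxyl and leaves the tertiary cyclopropanol (on a quaternary carbon) and the tertiary 8-hydroxyl free.

**Step 22**
Reactants: 32 seco-4,5 cyclopropanol alkenyl bromide (12-acetate)
Product: 33 ten-membered 2-ketone with 6-epi silyloxy group
Conditions: Pd(OAc)2 (10 mol %), XPhos (2-dicyclohexylphosphino-2′,4′,6′-triisopropylbiphenyl, 20 mol %), Cs2CO3 (2 equiv), toluene, 80 °C, syringe-pump addition of 32 to about 1 mM
Reagents that add atoms: none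
Why: Proposed new method: zerovalent palladium, formed in situ from Pd(OAc)2 and XPhos, inserts into the C5–Br bond, the caesium cyclopropoxide replaces bromide on palladium, β-carbon elimination driven by release of ring strain moves palladium to C4 (a palladium homoenolate of the C2 ketone), and C(sp3)–C(sp2) reductive elimination forms C4–C5. The closest known reaction type is the intermolecular palladium-catalysed ring-opening cross-coupling of cyclopropanols with aryl and alkenyl halides, and its use to close a medium ring is new. The ten-membered carbocycle closes by reductive elimination from an eleven-membered palladacycle in which C4 and C5 sit on the same metal, the methylene C16 staying exocyclic, and either cyclopropane CH2 may migrate because the two are equivalent. No stereocentre is created. The step needs reductive elimination to outrun β-hydride elimination from C4 (which would give a vinyl ketone and a reduced alkene) and ring closure to outrun oligomerisation; the bulky electron-rich biaryl phosphine and slow addition address these, while the trans arrangement of the C1 and C10 arms on ring A and the rigid lactone limit the conformations of the chain. Chlorine is absent at this stage because an allylic chloride would ionise with zerovalent palladium, and the cyclopropanol is the only hydroxyl that can both bind palladium and break a strained bond, the 8-hydroxyl being tertiary and unstrained.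

**Step 23**
Reactants: 33 ten-membered 2-ketone with 6-epi silyloxy group
Product: 34 (2R)-alcohol
Conditions: (S)-1-methyl-3,3-diphenyltetrahydro-1H,3H-pyrrolo[1,2-c][1,3,2]oxazaborole (1 equiv), catecholborane, toluene, −40 °C
Reagents that add atoms: none
Why: Corey–Bakshi–Shibata reduction under reagent control: the ketone lies between the quaternary C1 (large) and the C3 methylene (small), the clearest case for this catalyst, whose (S)-form should deliver hydride to give the 2R alcohol, and catecholborane spares the exocyclic alkene, lactone and acetate.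

**Step 24**
Reactants: 34 (2R)-alcohol
Product: 35 2,12-diacetate
Conditions: Ac2O, DMAP, pyridine, rt
Reagents that add atoms: acetic anhydride, CC(=O)OC(C)=O
Why: Catalysed acetylation of the hindered secondary 2-hydroxyl, the tertiary 8-hydroxyl being unreactive under these conditions.

**Step 25**
Reactants: 35 2,12-diacetate
Product: 36 6,8,9-triol
Conditions: HF·pyridine, THF, 0 °C to rt
Reagents that add atoms: none
Why: Fluoride cleavage of both tert-butyldimethylsilyl ethers under acidic, non-nucleophilic conditions that do not cause acetate migration.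

**Step 26**
Reactants: 36 6,8,9-triol
Product: 37 CNP0242711.1
Conditions: PPh3, hexachloroacetone, CH2Cl2, −20 to 0 °C
Reagents that add atoms: hexachloroacetone, ClC(Cl)(Cl)C(=O)C(Cl)(Cl)Cl
Why: Appel-type dehydroxy-chlorination: the least hindered, allylic 6-hydroxyl forms the alkoxyphosphonium ion and chloride displaces it by SN2 with inversion (6R alcohol to 6S chloride) with little allylic transposition, while the neopentyl-like 9-hydroxyl and the tertiary 8-hydroxyl are not substituted.

**Compound list**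

1 | 2,2-dimethoxyacetaldehyde | COC(OC)C=O | starting material
2 | methyl 2-(triphenylphosphoranylidene)propanoate | COC(=O)C(C)=P(c1ccccc1)(c1ccccc1)c1ccccc1 | starting material
3 | methyl (E)-4,4-dimethoxy-2-methylbut-2-enoate (formed in the flask) | COC(=O)/C(C)=C/C(OC)OC | intermediate
4 | methyl (E)-2-methyl-4-oxobut-2-enoate | COC(=O)/C(C)=C/C=O | intermediate
5 | (E)-penta-1,3-diene | C=C/C=C/C | starting material
6 | methyl (1S,5S,6S)-6-formyl-1,5-dimethylcyclohex-3-ene-1-carboxylate (ring A: C1 ester and β-methyl, C10 β-formyl, C11 β-methyl, C12=C13) | COC(=O)[C@]1(C)[C@H]([C@@H](C)C=CC1)C=O | intermediate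
7 | methyl (1S,5S,6S)-6-(dimethoxymethyl)-1,5-dimethylcyclohex-3-ene-1-carboxylate | COC(=O)[C@]1(C)[C@H]([C@@H](C)C=CC1)C(OC)OC | intermediate
8 | 1-[(1S,5S,6S)-6-(dimethoxymethyl)-1,5-dimethylcyclohex-3-en-1-yl]cyclopropan-1-ol | OC1(CC1)[C@]2(C)[C@H]([C@@H](C)C=CC2)C(OC)OC | intermediate
9 | triethylsilyl ether of 8 | CC[Si](CC)(CC)OC1(CC1)[C@]2(C)[C@H]([C@@H](C)C=CC2)C(OC)OC | intermediate
10 | 12α,13α-epoxide of 9 | CC[Si](CC)(CC)OC1(CC1)[C@]2(C)[C@H]([C@@H](C)[C@@H]3O[C@@H]3C2)C(OC)OC | intermediate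
11 | 12α-hydroxy-13-ene: ring A with C1 silyloxycyclopropyl, C10 dimethoxymethyl, C11 β-methyl | CC[Si](CC)(CC)OC1(CC1)[C@]2(C)[C@H]([C@@H](C)[C@H](O)C=C2)C(OC)OC | intermediate
12 | 12α-hydroxy-13α,14α-epoxide | CC[Si](CC)(CC)OC1(CC1)[C@]2(C)[C@H]([C@@H](C)[C@H](O)[C@@H]3O[C@@H]32)C(OC)OC | intermediate
13 | C9 methoxy(2,4,6-trimethylpyridinium-1-yl)methyl triflate, 12-O-TES (formed in the flask) | CC[Si](CC)(CC)OC1(CC1)[C@]2(C)[C@H]([C@@H](C)[C@H](O[Si](CC)(CC)CC)[C@@H]3O[C@@H]32)C(OC)[n+]1c(C)cc(C)cc1C.[O-]S(=O)(=O)C(F)(F)F | intermediate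
14 | ring-A C9 aldehyde: C1 1-(triethylsilyloxy)cyclopropyl, 12α-OTES, 13α,14α-epoxide, C10 β-formyl | CC[Si](CC)(CC)OC1(CC1)[C@]2(C)[C@H]([C@@H](C)[C@H](O[Si](CC)(CC)CC)[C@@H]3O[C@@H]32)C=O | intermediate
15 | 2,3-dibromoprop-1-ene | C=C(Br)CBr | starting material
16 | 1-{[(2-bromoprop-2-en-1-yl)oxy]methyl}-4-methoxybenzene | C=C(Br)COCc1ccc(OC)cc1 | intermediate
17 | {3-[(4-methoxybenzyl)oxy]prop-1-en-2-yl}lithium (formed in the flask) | [Li]C(=C)COCc1ccc(OC)cc1 | intermediate
18 | (9R)-9-hydroxy adduct: C8 bears exocyclic methylene and CH2O-PMB (C7) | CC[Si](CC)(CC)OC1(CC1)[C@]2(C)[C@H]([C@@H](C)[C@H](O[Si](CC)(CC)CC)[C@@H]3O[C@@H]32)[C@@H](O)C(=C)COCc1ccc(OC)cc1 | intermediate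
19 | 9-O-TBS ether of 18 | CC[Si](CC)(CC)OC1(CC1)[C@]2(C)[C@H]([C@@H](C)[C@H](O[Si](CC)(CC)CC)[C@@H]3O[C@@H]32)[C@@H](O[Si](C)(C)C(C)(C)C)C(=C)COCc1ccc(OC)cc1 | intermediate
20 | (9R)-9-OTBS C8 ketone with C7 CH2O-PMB | CC[Si](CC)(CC)OC1(CC1)[C@]2(C)[C@H]([C@@H](C)[C@H](O[Si](CC)(CC)CC)[C@@H]3O[C@@H]32)[C@@H](O[Si](C)(C)C(C)(C)C)C(=O)COCc1ccc(OC)cc1 | intermediate
21 | acrolein (prop-2-enal) | C=CC=O | starting material
22 | 2,3-dibromopropanal (formed in the flask) | O=CC(Br)CBr | intermediate
23 | 2-bromoprop-2-enal | C=C(Br)C=O | intermediate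
24 | dibutylboron (Z)-enolate of 20 (formed in the flask) | CC[Si](CC)(CC)OC1(CC1)[C@]2(C)[C@H]([C@@H](C)[C@H](O[Si](CC)(CC)CC)[C@@H]3O[C@@H]32)[C@@H](O[Si](C)(C)C(C)(C)C)/C(OB(CCCC)CCCC)=C/OCc1ccc(OC)cc1 | intermediate
25 | (6S,7S,9R)-aldol adduct: 6-OH, 7-O-PMB, C8 ketone, 9-OTBS, C5(Br)=C16 | CC[Si](CC)(CC)OC1(CC1)[C@]2(C)[C@H]([C@@H](C)[C@H](O[Si](CC)(CC)CC)[C@@H]3O[C@@H]32)[C@@H](O[Si](C)(C)C(C)(C)C)C(=O)[C@@H](OCc1ccc(OC)cc1)[C@H](O)C(Br)=C | intermediate
26 | 6-O-TBS ether of 25 | CC[Si](CC)(CC)OC1(CC1)[C@]2(C)[C@H]([C@@H](C)[C@H](O[Si](CC)(CC)CC)[C@@H]3O[C@@H]32)[C@@H](O[Si](C)(C)C(C)(C)C)C(=O)[C@@H](OCc1ccc(OC)cc1)[C@H](O[Si](C)(C)C(C)(C)C)C(Br)=C | intermediate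
27 | (6S,7S,9R)-7-hydroxy C8 ketone, 6,9-bis-OTBS | CC[Si](CC)(CC)OC1(CC1)[C@]2(C)[C@H]([C@@H](C)[C@H](O[Si](CC)(CC)CC)[C@@H]3O[C@@H]32)[C@@H](O[Si](C)(C)C(C)(C)C)C(=O)[C@@H](O)[C@H](O[Si](C)(C)C(C)(C)C)C(Br)=C | intermediate
28 | 7-O-(2-bromopropanoyl) ester of 27 (bromide epimers) | CC[Si](CC)(CC)OC1(CC1)[C@]2(C)[C@H]([C@@H](C)[C@H](O[Si](CC)(CC)CC)[C@@H]3O[C@@H]32)[C@@H](O[Si](C)(C)C(C)(C)C)C(=O)[C@@H](OC(=O)C(C)Br)[C@H](O[Si](C)(C)C(C)(C)C)C(Br)=C | intermediate
29 | trivalent samarium ester enolate of 28 (formed in the flask) | CC[Si](CC)(CC)OC1(CC1)[C@]2(C)[C@H]([C@@H](C)[C@H](O[Si](CC)(CC)CC)[C@@H]3O[C@@H]32)[C@@H](O[Si](C)(C)C(C)(C)C)C(=O)[C@@H](OC(O[Sm](I)I)=CC)[C@H](O[Si](C)(C)C(C)(C)C)C(Br)=C | intermediate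
30 | β-hydroxy-γ-lactone (6S,7S,8S,9R,17R): cyclopropyl-OTES, 12-OTES, 6,9-bis-OTBS, 8-OH | CC[Si](CC)(CC)OC1(CC1)[C@]2(C)[C@H]([C@@H](C)[C@H](O[Si](CC)(CC)CC)[C@@H]3O[C@@H]32)[C@@H](O[Si](C)(C)C(C)(C)C)[C@]2(O)[C@@H](C)C(=O)O[C@H]2[C@H](O[Si](C)(C)C(C)(C)C)C(Br)=C | intermediate
31 | cyclopropanol 12-ol (both triethylsilyl groups removed) | OC1(CC1)[C@]2(C)[C@H]([C@@H](C)[C@H](O)[C@@H]3O[C@@H]32)[C@@H](O[Si](C)(C)C(C)(C)C)[C@]2(O)[C@@H](C)C(=O)O[C@H]2[C@H](O[Si](C)(C)C(C)(C)C)C(Br)=C | intermediate
32 | seco-4,5 cyclopropanol alkenyl bromide: 12-OAc, 6,9-bis-OTBS, 8-OH | OC1(CC1)[C@]2(C)[C@H]([C@@H](C)[C@H](OC(C)=O)[C@@H]3O[C@@H]32)[C@@H](O[Si](C)(C)C(C)(C)C)[C@]2(O)[C@@H](C)C(=O)O[C@H]2[C@H](O[Si](C)(C)C(C)(C)C)C(Br)=C | intermediate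
33 | ten-membered 2-ketone with 6-epi (6R) silyloxy group | C=C1CCC(=O)[C@]2(C)[C@H]([C@@H](C)[C@H](OC(C)=O)[C@@H]3O[C@@H]32)[C@@H](O[Si](C)(C)C(C)(C)C)[C@]2(O)[C@@H](C)C(=O)O[C@H]2[C@@H]1O[Si](C)(C)C(C)(C)C | intermediate
34 | (2R)-alcohol | C=C1CC[C@@H](O)[C@]2(C)[C@H]([C@@H](C)[C@H](OC(C)=O)[C@@H]3O[C@@H]32)[C@@H](O[Si](C)(C)C(C)(C)C)[C@]2(O)[C@@H](C)C(=O)O[C@H]2[C@@H]1O[Si](C)(C)C(C)(C)C | intermediate
35 | 2,12-diacetate, 6,9-bis-OTBS | C=C1CC[C@@H](OC(C)=O)[C@]2(C)[C@H]([C@@H](C)[C@H](OC(C)=O)[C@@H]3O[C@@H]32)[C@@H](O[Si](C)(C)C(C)(C)C)[C@]2(O)[C@@H](C)C(=O)O[C@H]2[C@@H]1O[Si](C)(C)C(C)(C)C | intermediate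
36 | 6,8,9-triol (6R) 2,12-diacetate | C=C1CC[C@@H](OC(C)=O)[C@]2(C)[C@H]([C@@H](C)[C@H](OC(C)=O)[C@@H]3O[C@@H]32)[C@@H](O)[C@]2(O)[C@@H](C)C(=O)O[C@H]2[C@@H]1O | intermediate
37 | CNP0242711.1 (1S,2R,6S,7R,8R,9R,10S,11R,12S,13S,14R,17R) | C=C1CC[C@@H](OC(C)=O)[C@]2(C)[C@H]([C@@H](C)[C@H](OC(C)=O)[C@@H]3O[C@@H]32)[C@@H](O)[C@]2(O)[C@@H](C)C(=O)O[C@H]2[C@H]1Cl | target

**Step count**

Total: 26 steps. Longest linear sequence: 24 steps (steps 1–9, 11–13 and 15–26; steps 10 and 14 make side reagents).

**Steps most likely to fail**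

Step 22 (ring closure). The C4 alkylpalladium may lose a β-hydrogen, or intermolecular coupling may outpace transannular reductive elimination, so that no ten-membered ring forms. The fallback keeps the C4–C5 bond but makes it by a B-alkyl Suzuki–Miyaura macrocyclisation, a known way to close rings. It sets out from cyclopropanol 32. NBS in CH2Cl2 at 0 °C opens the cyclopropanol to the β-bromo ketone F1. Et3N eliminates HBr to give the vinyl ketone F2. NaBH4 with CeCl3·7H2O gives the allylic alcohol F3 (both C2 epimers are usable). 9-BBN hydroborates the monosubstituted alkene in preference to the bromoalkene to give the alkylborane F4. Without isolation, Pd(dppf)Cl2, AsPh3 and Cs2CO3 in DMF/THF/H2O at high dilution couple the borane with the C5 bromide to give the ten-membered 2-alcohol F5. Dess–Martin oxidation of F5 returns to ketone 33.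

Step 26 (chlorination). Activation of the 9-hydroxyl may compete, or chloride may enter at C16 with allylic transposition, or ionisation may erode inversion. The fallback changes the order of events so that only one secondary hydroxyl is free and activation is separated from displacement. It sets out from diacetate 35. HF·pyridine buffered with pyridine at 0 °C, stopped after cleavage of the allylic ether only, gives the 6-hydroxy 9-silyl ether F6. MsCl and Et3N at −30 °C give the mesylate F7. LiCl in DMF at 0 °C displaces it with inversion to the 6S chloride F8. HF·pyridine then removes the 9-O-silyl group and the route is rejoined at 37.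

Step 4 (Kulinkovich reaction). Addition of the titanacyclopropane to an ester on a quaternary carbon with a branched neighbour may be too slow, leaving starting material or giving simple ethyl addition. The fallback builds the cyclopropane by carbenoid addition instead. It sets out from ester 7. Me3SiCH2Li gives the α-silyl ketone F9, which methanol desilylates on work-up to the methyl ketone F10. LiN(iPr)2 and TESCl give the triethylsilyl enol ether F11. Simmons–Smith cyclopropanation (Et2Zn, CH2I2) of the electron-rich enol ether, faster than that of the ring alkene, gives the silyl-protected cyclopropanol directly, and the route is rejoined at 9.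

**Further compounds**

F1 | step 22 | β-bromo ketone (C2 ketone, C4 bromide) from ring opening of 32 | BrCCC(=O)[C@]2(C)[C@H]([C@@H](C)[C@H](OC(C)=O)[C@@H]3O[C@@H]32)[C@@H](O[Si](C)(C)C(C)(C)C)[C@]2(O)[C@@H](C)C(=O)O[C@H]2[C@H](O[Si](C)(C)C(C)(C)C)C(Br)=C
F2 | step 22 | vinyl ketone (C2 ketone, C3=C4) | C=CC(=O)[C@]2(C)[C@H]([C@@H](C)[C@H](OC(C)=O)[C@@H]3O[C@@H]32)[C@@H](O[Si](C)(C)C(C)(C)C)[C@]2(O)[C@@H](C)C(=O)O[C@H]2[C@H](O[Si](C)(C)C(C)(C)C)C(Br)=C
F3 | step 22 | allylic alcohol (C2 epimers) | C=CC(O)[C@]2(C)[C@H]([C@@H](C)[C@H](OC(C)=O)[C@@H]3O[C@@H]32)[C@@H](O[Si](C)(C)C(C)(C)C)[C@]2(O)[C@@H](C)C(=O)O[C@H]2[C@H](O[Si](C)(C)C(C)(C)C)C(Br)=C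
F4 | step 22 | C4 B-alkyl-9-borabicyclo[3.3.1]nonane | OC(CCB1C2CCCC1CCC2)[C@]3(C)[C@H]([C@@H](C)[C@H](OC(C)=O)[C@@H]4O[C@@H]43)[C@@H](O[Si](C)(C)C(C)(C)C)[C@]3(O)[C@@H](C)C(=O)O[C@H]3[C@H](O[Si](C)(C)C(C)(C)C)C(Br)=C
F5 | step 22 | ten-membered 2-alcohol (C2 epimers) | C=C1CCC(O)[C@]2(C)[C@H]([C@@H](C)[C@H](OC(C)=O)[C@@H]3O[C@@H]32)[C@@H](O[Si](C)(C)C(C)(C)C)[C@]2(O)[C@@H](C)C(=O)O[C@H]2[C@@H]1O[Si](C)(C)C(C)(C)C
F6 | step 26 | 6-hydroxy 9-O-TBS 2,12-diacetate | C=C1CC[C@@H](OC(C)=O)[C@]2(C)[C@H]([C@@H](C)[C@H](OC(C)=O)[C@@H]3O[C@@H]32)[C@@H](O[Si](C)(C)C(C)(C)C)[C@]2(O)[C@@H](C)C(=O)O[C@H]2[C@@H]1O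
F7 | step 26 | 6-O-mesylate of F6 | C=C1CC[C@@H](OC(C)=O)[C@]2(C)[C@H]([C@@H](C)[C@H](OC(C)=O)[C@@H]3O[C@@H]32)[C@@H](O[Si](C)(C)C(C)(C)C)[C@]2(O)[C@@H](C)C(=O)O[C@H]2[C@@H]1OS(C)(=O)=O
F8 | step 26 | (6S)-6-chloro 9-O-TBS 2,12-diacetate | C=C1CC[C@@H](OC(C)=O)[C@]2(C)[C@H]([C@@H](C)[C@H](OC(C)=O)[C@@H]3O[C@@H]32)[C@@H](O[Si](C)(C)C(C)(C)C)[C@]2(O)[C@@H](C)C(=O)O[C@H]2[C@H]1Cl
F9 | step 4 | (trimethylsilyl)methyl ketone at C2 | C[Si](C)(C)CC(=O)[C@]1(C)[C@H]([C@@H](C)C=CC1)C(OC)OC
F10 | step 4 | methyl ketone at C2 | CC(=O)[C@]1(C)[C@H]([C@@H](C)C=CC1)C(OC)OC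
F11 | step 4 | triethylsilyl enol ether of F10 | C=C(O[Si](CC)(CC)CC)[C@]1(C)[C@H]([C@@H](C)C=CC1)C(OC)OC
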